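**Retrosynthetic overview**
1. The target is a (1S,2R,5S,6R)-2,6-diaryl-3,7-dioxabicyclo[3.3.0]octane. Ring D–O carries an erythro (7S,8R) arylglycerol unit ending in ring E; ring C–O carries a threo (7R,8R) unit on ring B, which is itself O-linked to an erythro (7R,8S) unit ending in ring A.
2. Each aryl–O–C8/C7–C8 junction is cut by an oxazolidinone-controlled glycolate syn-aldol (aryloxyacetyl imide plus aryl aldehyde gives threo). The two erythro units follow by Mitsunobu inversion at C7. The ring A/ring B unit is made apart as an aldehyde and joined last.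
3. Core: the chain C8–C1–C5–C4, with aryl carbinol carbon C2 (ring C) on C1 and C6 (ring D) on C5, is read as a furan-2(5H)-one (C8 lactone carbonyl, C1 α-carbon, C5 β-carbon, C4 acetal carbon). It has accepted a ring D acyl-anion equivalent at C5 and the ring C aldehyde at C1, so bonds C5–C6 and C1–C2 form in one flask on a (5S)-5-menthyloxy butenolide.
4. Ring order: the key step closes no ring. Both tetrahydrofuran rings (O3 between C2 and C4, O7 between C6 and C8) close together afterwards under acid through benzylic cations. The arms are then grown, ring D first, ring C second.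

Key step: step 6

Locants: the core is numbered as 3,7-dioxabicyclo[3.3.0]octane; in each arylglycerol unit (A, B, E, named after its aryl ring) C7 is the benzylic carbon, C8 the aryloxy-bearing carbon, C9 the terminal carbon; Xc(S) and Xc(R) are (S)- and (R)-4-benzyl-2-oxooxazolidin-3-yl.
Assumption: the carbinol carbon made in step 6 (C2) and the one made in step 8 (C6) are carried as whatever epimers form (12–14 are drawn as one C2 epimer, C6 in 14 undefined), because step 9 re-sets both.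

**Step 1**
Reactants: 1 furfural
Product: 2 5-hydroxyfuran-2(5H)-one (racemic)
Conditions: O2, hν (visible), rose bengal (C20H2Cl4I4Na2O5, cat.), MeOH, rt
Reagents that add atoms: oxygen, O=O
Why: Dye-sensitised photo-oxygenation: singlet oxygen adds across C2/C5 of the furan ([4+2]) and methanolysis of the endoperoxide expels the formyl carbon as methyl formate, leaving the γ-hydroxybutenolide (C5 racemic, set in step 2).

**Step 2**
Reactants: 2 5-hydroxyfuran-2(5H)-one; 3 (+)-menthol [(1S,2R,5S)]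
Product: 4 (5S)-5-[(1S,2R,5S)-menthyloxy]furan-2(5H)-one
Conditions: (1S)-(+)-10-camphorsulfonic acid (cat.), toluene, reflux (Dean–Stark); crystallise from petroleum ether, −20 °C; mother liquor re-equilibrated with the same acid and recrystallised
Reagents that add atoms: none
Why: Acid-catalysed acetalisation of the lactol gives both C5 epimers, which interconvert under the acid while the (5S) epimer crystallises (crystallisation-driven epimer enrichment, the mirror image of the familiar (5R)/(−)-menthyl case), so C5 is set by the purchased menthol centres.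

**Step 3**
Reactants: 5 syringaldehyde; 6 1,3-propanedithiol
Product: 7 2-(4-hydroxy-3,5-dimethoxyphenyl)-1,3-dithiane
Conditions: BF3·OEt2 (cat.), CH2Cl2, 0 °C → rt
Reagents that add atoms: none
Why: Lewis-acid-catalysed thioacetalisation of the aldehyde; the free phenol is inert, and the dithiane is made before the acid-labile MOM group is introduced.

**Step 4**
Reactants: 7 2-(4-hydroxy-3,5-dimethoxyphenyl)-1,3-dithiane
Product: 8 2-[3,5-dimethoxy-4-(methoxymethoxy)phenyl]-1,3-dithiane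
Conditions: MOMCl, iPr2NEt, CH2Cl2, 0 °C → rt
Reagents that add atoms: chloromethyl methyl ether, COCCl
Why: Williamson-type O-alkylation of the hindered phenol by the very reactive chloromethyl ether under amine base; the dithiane is untouched.

**Step 5**
Reactants: 5 syringaldehyde
Product: 9 4-benzyloxy-3,5-dimethoxybenzaldehyde
Conditions: BnBr, K2CO3, DMF, rt
Reagents that add atoms: benzyl bromide, BrCc1ccccc1
Why: Williamson ether synthesis on the phenoxide with a benzylic bromide.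

**Step 6**
Reactants: 8 2-[3,5-dimethoxy-4-(methoxymethoxy)phenyl]-1,3-dithiane; 4 (5S)-5-[(1S,2R,5S)-menthyloxy]furan-2(5H)-one; 9 4-benzyloxy-3,5-dimethoxybenzaldehyde
Product: 12 (3R,4S,5S)-3-[(R)-(4-benzyloxy-3,5-dimethoxyphenyl)(hydroxy)methyl]-4-{2-[3,5-dimethoxy-4-(methoxymethoxy)phenyl]-1,3-dithian-2-yl}-5-[(1S,2R,5S)-menthyloxy]dihydrofuran-2(3H)-one, via 2-lithio-1,3-dithiane 10 (not isolated), via lithium lactone enolate 11 (not isolated)
Conditions: n-BuLi (1.05 equiv), THF, −78 → −30 °C; 4, −78 °C; 9 (1.2 equiv), −78 °C; AcOH, −78 °C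
Reagents that add atoms: none
Why: n-BuLi removes the C2–H of dithiane 8 (acidified by two sulfur atoms and the aryl ring) to give 10, a soft, delocalised acyl-anion equivalent that adds 1,4 to butenolide 4 at the β-carbon (future C5) on the face anti to the menthyloxy group of the neighbouring acetal carbon; the resulting lithium enolate 11 then adds through its α-carbon (future C1) to aldehyde 9 on the face anti to the new, very bulky dithianyl group, so the three ring substituents end up trans,trans. The closest known reaction type is the tandem Michael addition–aldol trapping of lithiated 2-aryl-1,3-dithianes on 5-alkoxyfuran-2(5H)-ones used for lignan lactones. No ring is closed; the step forms bonds C5–C6 and C1–C2 and three stereocentres. C5 is controlled by the acetal stereocentre of 4, C1 by the C5 substituent just installed, and the carbinol carbon C2 is not controlled and need not be, because it is re-set in step 9. The selectivities needed are 1,4- over 1,2-addition, secured by the stabilised benzylic dithianyl anion (any carbonyl adduct reverts and drains into the conjugate adduct), and anti attack twice, secured by the single acetal centre. The cold AcOH quench protonates the lithium aldolate before it can undergo retro-aldol cleavage.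

**Step 7**
Reactants: 12 dithianyl lactone from step 6
Product: 13 (3R,4S,5S)-3-[(R)-(4-benzyloxy-3,5-dimethoxyphenyl)(hydroxy)methyl]-4-[3,5-dimethoxy-4-(methoxymethoxy)benzoyl]-5-[(1S,2R,5S)-menthyloxy]dihydrofuran-2(3H)-one
Conditions: Hg(ClO4)2·3H2O, CaCO3, THF–H2O (5:1), 0 °C → rt
Reagents that add atoms: water, O
Why: Thiophilic divalent mercury binds both sulfur atoms and water hydrolyses the thionium ion to the aryl ketone (dithiane hydrolysis), CaCO3 buffering the liberated HClO4 so that the MOM ether, the menthyl acetal and the β-hydroxy lactone survive; the ketone may equilibrate with the cyclic hemiketal formed with the C2 hydroxyl, which does not matter for step 8.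

**Step 8**
Reactants: 13 keto lactone
Product: 14 (2S,3S)-2-[(R)-(4-benzyloxy-3,5-dimethoxyphenyl)(hydroxy)methyl]-3-{[3,5-dimethoxy-4-(methoxymethoxy)phenyl](hydroxy)methyl}butane-1,4-diol (tetrol; butane C2 = core C1, butane C3 = core C5; C6 carbinol as epimers)
Conditions: LiAlH4 (excess), THF, 0 °C → rt; aqueous NaOH work-up
Reagents that add atoms: none
Why: Hydride reduces the ketone, the lactone and, after the hemiacetal alkoxide has expelled menthoxide, the unmasked C4 aldehyde, giving the tetrol in one operation; C1 and C5 are not touched and the new C6 carbinol may form as either epimer.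

**Step 9**
Reactants: 14 tetrol
Product: 15 (1S,2R,5S,6R)-2-(4-benzyloxy-3,5-dimethoxyphenyl)-6-(4-hydroxy-3,5-dimethoxyphenyl)-3,7-dioxabicyclo[3.3.0]octane (ring C O-benzyl, ring D free phenol)
Conditions: HCl (1.25 M in MeOH), CH2Cl2–MeOH, 0 °C → rt, monitored; NaHCO3 quench
Reagents that add atoms: none
Why: Acid removes the MOM group and ionises both benzylic carbinols to 4-oxygen-stabilised, quinone-methide-like cations, each captured by the 1,4-related primary hydroxyl (C2 by C4–OH, C6 by C8–OH; SN1 cycloetherification, 5-exo-trig); each aryl group takes the exo (convex) position trans to the adjacent ring-fusion substituent, which means 2R,6R on the 1S,5S skeleton whatever the carbinol configurations, and the reaction is stopped at conversion because prolonged acid would re-ionise the product and epimerise C2/C6.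

**Step 10**
Reactants: 16 (S)-4-benzyloxazolidin-2-one
Product: 18 (S)-4-benzyl-3-(bromoacetyl)oxazolidin-2-one, via N-lithio oxazolidinone 17 (not isolated)
Conditions: n-BuLi, THF, −78 °C; BrCH2COBr, −78 → 0 °C
Reagents that add atoms: bromoacetyl bromide, BrCC(Br)=O
Why: N-acylation of the lithium salt of the oxazolidinone by the acid bromide, acyl substitution being faster than displacement of the α-bromide; the auxiliary stereocentre is unaffected.

**Step 11**
Reactants: 19 vanillin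
Product: 20 3-methoxy-4-(triisopropylsilyloxy)benzaldehyde
Conditions: TIPSCl, imidazole, DMF, rt
Reagents that add atoms: triisopropylsilyl chloride, CC(C)[Si](Cl)(C(C)C)C(C)C
Why: Imidazole-mediated silylation of the phenol; the TIPS ether is chosen because it survives carbonate, borohydride and hydrogenolysis and leaves with fluoride at the end.

**Step 12**
Reactants: 15 mono-benzyl furofuran phenol; 18 (S)-4-benzyl-3-(bromoacetyl)oxazolidin-2-one
Product: 21 (S)-4-benzyl-3-[2-(4-{(1S,2R,5S,6R)-6-(4-benzyloxy-3,5-dimethoxyphenyl)-3,7-dioxabicyclo[3.3.0]octan-2-yl}-2,6-dimethoxyphenoxy)acetyl]oxazolidin-2-one (ring D–O–CH2–CO–Xc(S))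
Conditions: K2CO3, acetone, rt
Reagents that add atoms: none
Why: Williamson etherification: the syringyl phenoxide displaces bromide from the α-bromo imide (carbonyl-activated SN2) faster than it attacks the imide carbonyl.

**Step 13**
Reactants: 21 ring D glycolyl imide; 20 3-methoxy-4-(triisopropylsilyloxy)benzaldehyde
Product: 23 syn-aldol imide, ring D–O–CH(CO–Xc(S))–CH(OH)–ring E(OTIPS), (2S,3R) in the acyl chain, ring C O-benzyl, via dibutylboron Z-enolate 22 (not isolated)
Conditions: Bu2BOTf (1.3 equiv), iPr2NEt (1.6 equiv), CH2Cl2, −78 → 0 °C; 20, −78 → 0 °C; pH 7 buffer–MeOH–30% H2O2, 0 °C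
Reagents that add atoms: none
Why: Evans syn-aldol reaction: the Z boron enolate adds to the aldehyde through a chair Zimmerman–Traxler transition state on the face away from the benzyl group of the (S)-auxiliary, setting C8 and C7 as the (2S,3R) syn imide, which is the threo (7R,8R) arrangement once C9 is reduced.

**Step 14**
Reactants: 23 syn-aldol imide
Product: 24 compound 15 etherified at ring D–O with (1R,2R)-1,3-dihydroxy-1-[3-methoxy-4-(triisopropylsilyloxy)phenyl]propan-2-yl (unit E, threo 7R,8R)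
Conditions: LiBH4, MeOH (1 equiv), THF, 0 °C
Reagents that add atoms: none
Why: Reductive cleavage of the N-acyl oxazolidinone at the more electrophilic exocyclic carbonyl gives the C9 alcohol and returns the auxiliary; ethers and both new stereocentres are untouched.

**Step 15**
Reactants: 24 threo diol
Product: 25 the C9 tert-butyldimethylsilyl ether of 24 (unit E: C9–OTBS, C7–OH, 7R,8R)
Conditions: TBSCl (1.1 equiv), imidazole, CH2Cl2, 0 °C
Reagents that add atoms: tert-butyldimethylsilyl chloride, CC(C)(C)[Si](C)(C)Cl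
Why: Kinetic silylation of the primary C9 hydroxyl in preference to the hindered secondary benzylic C7 hydroxyl.

**Step 16**
Reactants: 25 ring C benzyl ether
Product: 26 compound 25 with the ring C phenol free
Conditions: H2 (1 atm), 10% Pd/C, EtOAc, rt
Reagents that add atoms: none
Why: Hydrogenolysis of the phenolic benzyl ether, which under neutral conditions at 1 atm is far faster than cleavage of the benzylic C–O bonds of the furofuran or of the C7 alcohol; silyl ethers are inert.

**Step 17**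
Reactants: 26 ring C phenol; 18 (S)-4-benzyl-3-(bromoacetyl)oxazolidin-2-one
Product: 27 compound 26 O-alkylated at ring C–O with CH2–CO–Xc(S) (unit E still threo, C7–OH free)
Conditions: K2CO3, acetone, rt
Reagents that add atoms: none
Why: Williamson etherification as in step 12; carbonate deprotonates only the ring C phenol, so the C7 alcohol of unit E is not alkylated.

**Step 18**
Reactants: 27 ring C glycolyl imide with free C7–OH
Product: 28 compound 27 inverted and benzoylated at C7 of unit E (erythro 7S,8R; C7–OBz, C9–OTBS, ring E–OTIPS)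
Conditions: PhCO2H, PPh3, DIAD, THF, 0 °C → rt
Reagents that add atoms: benzoic acid, OC(=O)c1ccccc1
Why: Mitsunobu esterification: the only free hydroxyl is turned into its oxyphosphonium ion and displaced by benzoate with inversion at C7 (threo 7R,8R to erythro 7S,8R), the inductively withdrawing β-aryloxy group disfavouring ionisation; the benzoate then protects C7–OH during the second aldol.

**Step 19**
Reactants: 29 (R)-4-benzyloxazolidin-2-one
Product: 31 (R)-4-benzyl-3-(bromoacetyl)oxazolidin-2-one, via N-lithio oxazolidinone 30 (not isolated)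
Conditions: n-BuLi, THF, −78 °C; BrCH2COBr, −78 → 0 °C
Reagents that add atoms: bromoacetyl bromide, BrCC(Br)=O
Why: N-acylation of the lithiated oxazolidinone as in step 10.

**Step 20**
Reactants: 32 (E)-isoeugenol; 31 (R)-4-benzyl-3-(bromoacetyl)oxazolidin-2-one
Product: 33 (R)-4-benzyl-3-{2-[2-methoxy-4-((E)-prop-1-enyl)phenoxy]acetyl}oxazolidin-2-one
Conditions: K2CO3, acetone, rt
Reagents that add atoms: none
Why: Williamson etherification as in step 12; the propenyl group, a masked ring B aldehyde, is inert.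

**Step 21**
Reactants: 33 ring B glycolyl imide; 20 3-methoxy-4-(triisopropylsilyloxy)benzaldehyde
Product: 35 (R)-4-benzyl-3-{(2R,3S)-3-hydroxy-3-[3-methoxy-4-(triisopropylsilyloxy)phenyl]-2-[2-methoxy-4-((E)-prop-1-enyl)phenoxy]propanoyl}oxazolidin-2-one, via dibutylboron Z-enolate 34 (not isolated)
Conditions: Bu2BOTf (1.2 equiv), iPr2NEt (1.5 equiv), CH2Cl2, −78 → 0 °C; 20, −78 → 0 °C; pH 7 buffer–MeOH–30% H2O2, 0 °C
Reagents that add atoms: none
Why: Evans syn-aldol reaction as in step 13 but with the (R)-auxiliary, which gives the opposite sense, the (2R,3S) imide, i.e. threo (7S,8S) after reduction.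

**Step 22**
Reactants: 35 syn-aldol imide
Product: 36 (1S,2S)-1-[3-methoxy-4-(triisopropylsilyloxy)phenyl]-2-[2-methoxy-4-((E)-prop-1-enyl)phenoxy]propane-1,3-diol
Conditions: LiBH4, MeOH (1 equiv), THF, 0 °C
Reagents that add atoms: none
Why: Reductive removal of the auxiliary as in step 14; the alkene and the silyl ether are inert.

**Step 23**
Reactants: 36 threo diol
Product: 37 (1S,2S)-3-(tert-butyldimethylsilyloxy)-1-[3-methoxy-4-(triisopropylsilyloxy)phenyl]-2-[2-methoxy-4-((E)-prop-1-enyl)phenoxy]propan-1-ol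
Conditions: TBSCl (1.1 equiv), imidazole, CH2Cl2, 0 °C
Reagents that add atoms: tert-butyldimethylsilyl chloride, CC(C)(C)[Si](C)(C)Cl
Why: Selective silylation of the primary hydroxyl as in step 15.

**Step 24**
Reactants: 37 C9 silyl ether
Product: 38 (1R,2S)-3-(tert-butyldimethylsilyloxy)-1-[3-methoxy-4-(triisopropylsilyloxy)phenyl]-2-[2-methoxy-4-((E)-prop-1-enyl)phenoxy]propyl benzoate
Conditions: PhCO2H, PPh3, THF, 0 °C; DIAD added last, 0 °C → rt
Reagents that add atoms: benzoic acid, OC(=O)c1ccccc1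
Why: Mitsunobu inversion at C7 as in step 18 (threo 7S,8S to erythro 7R,8S), the azodicarboxylate being added last so that it is consumed by PPh3 and not by the electron-rich styrene.

**Step 25**
Reactants: 38 propenyl arene
Product: 39 (1R,2S)-3-(tert-butyldimethylsilyloxy)-2-(4-formyl-2-methoxyphenoxy)-1-[3-methoxy-4-(triisopropylsilyloxy)phenyl]propyl benzoate (ring A/ring B aldehyde)
Conditions: OsO4 (2 mol%), NaIO4 (4 equiv), 2,6-lutidine, dioxane–H2O (3:1), rt
Reagents that add atoms: sodium periodate NaIO4, [Na+].[O-]I(=O)(=O)=O (terminal oxidant that supplies the aldehyde oxygen)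
Why: Lemieux–Johnson oxidation: catalytic osmylation of the only alkene and periodate cleavage of the diol unveil the ring B aldehyde; arenes, benzoate and silyl ethers are inert.

**Step 26**
Reactants: 28 ring C glycolyl imide; 39 ring A/ring B aldehyde
Product: 41 syn-aldol imide, ring C–O–CH(CO–Xc(S))–CH(OH)–ring B, (2S,3R) in the acyl chain; units A (7R,8S) and E (7S,8R) each with C7–OBz, C9–OTBS and aryl–OTIPS, via dibutylboron Z-enolate 40 (not isolated)
Conditions: Bu2BOTf (1.3 equiv), iPr2NEt (1.6 equiv), CH2Cl2, −78 → 0 °C; 39 (1.3 equiv), −78 → 0 °C; pH 7 buffer–MeOH–30% H2O2, 0 °C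
Reagents that add atoms: none
Why: Evans syn-aldol reaction as in step 13: the (S)-auxiliary on the ring C glycolate sets unit B as the (2S,3R) imide, i.e. threo (7R,8R), the remote stereocentres of both partners having no say.

**Step 27**
Reactants: 41 syn-aldol imide
Product: 42 tetrasilyl ether of the target (C9–OTBS on units A and E, ring A and ring E phenols as TIPS ethers, all other hydroxyls free)
Conditions: LiBH4 (excess), MeOH, THF, 0 °C → rt
Reagents that add atoms: none
Why: Borohydride reduces the imide to the C9 alcohol of unit B, releasing the auxiliary, and cleaves both secondary benzoates as benzyl alcohol; no stereocentre is affected and the silyl ethers stay.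

**Step 28**
Reactants: 42 tetrasilyl ether
Product: 43 target CNP0316493.1
Conditions: TBAF, AcOH, THF, 0 °C → rt
Reagents that add atoms: none
Why: Fluoride cleaves the two primary TBS ethers and the two aryl TIPS ethers (Si–F bond formation), AcOH buffering the phenoxides so that the 4-hydroxybenzylic aryl ether units never meet strong base.

**Compound list**
1 | furfural | O=Cc1ccco1 | starting material
2 | 5-hydroxyfuran-2(5H)-one (racemic) | O=C1C=CC(O)O1 | intermediate
3 | (+)-menthol, (1S,2R,5S) | C[C@H]1CC[C@@H]([C@H](C1)O)C(C)C | starting material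
4 | (5S)-5-[(1S,2R,5S)-menthyloxy]furan-2(5H)-one | O=C1C=C[C@@H](O[C@H]2C[C@@H](C)CC[C@@H]2C(C)C)O1 | intermediate
5 | syringaldehyde | COc1cc(C=O)cc(OC)c1O | starting material
6 | 1,3-propanedithiol | SCCCS | starting material
7 | 2-(4-hydroxy-3,5-dimethoxyphenyl)-1,3-dithiane | COc1cc(cc(OC)c1O)C1SCCCS1 | intermediate
8 | 2-[3,5-dimethoxy-4-(methoxymethoxy)phenyl]-1,3-dithiane | COCOc1c(OC)cc(cc1OC)C1SCCCS1 | intermediate
9 | 4-benzyloxy-3,5-dimethoxybenzaldehyde | COc1cc(C=O)cc(OC)c1OCc1ccccc1 | intermediate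
10 | 2-lithio-2-[3,5-dimethoxy-4-(methoxymethoxy)phenyl]-1,3-dithiane | [Li]C1(SCCCS1)c1cc(OC)c(OCOC)c(OC)c1 | intermediate
11 | lithium enolate of (4S,5S)-4-(2-aryl-1,3-dithian-2-yl)-5-menthyloxydihydrofuran-2(3H)-one | [Li]OC1=C[C@H](C2(SCCCS2)c2cc(OC)c(OCOC)c(OC)c2)[C@@H](O[C@H]2C[C@@H](C)CC[C@@H]2C(C)C)O1 | intermediate
12 | (3R,4S,5S)-3-[(R)-(4-benzyloxy-3,5-dimethoxyphenyl)(hydroxy)methyl]-4-{2-[3,5-dimethoxy-4-(methoxymethoxy)phenyl]-1,3-dithian-2-yl}-5-[(1S,2R,5S)-menthyloxy]dihydrofuran-2(3H)-one (carbinol drawn as one epimer) | COc1cc(cc(OC)c1OCc1ccccc1)[C@H](O)[C@@H]1C(=O)O[C@H](O[C@H]2C[C@@H](C)CC[C@@H]2C(C)C)[C@H]1C1(SCCCS1)c1cc(OC)c(OCOC)c(OC)c1 | intermediate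
13 | (3R,4S,5S)-3-[(R)-(4-benzyloxy-3,5-dimethoxyphenyl)(hydroxy)methyl]-4-[3,5-dimethoxy-4-(methoxymethoxy)benzoyl]-5-[(1S,2R,5S)-menthyloxy]dihydrofuran-2(3H)-one | COc1cc(cc(OC)c1OCc1ccccc1)[C@H](O)[C@@H]1C(=O)O[C@H](O[C@H]2C[C@@H](C)CC[C@@H]2C(C)C)[C@H]1C(=O)c1cc(OC)c(OCOC)c(OC)c1 | intermediate
14 | (2S,3S)-2-[(R)-(4-benzyloxy-3,5-dimethoxyphenyl)(hydroxy)methyl]-3-{[3,5-dimethoxy-4-(methoxymethoxy)phenyl](hydroxy)methyl}butane-1,4-diol (second carbinol as epimers) | COc1cc(cc(OC)c1OCc1ccccc1)[C@H](O)[C@H](CO)[C@@H](CO)C(O)c1cc(OC)c(OCOC)c(OC)c1 | intermediate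
15 | (1S,2R,5S,6R)-2-(4-benzyloxy-3,5-dimethoxyphenyl)-6-(4-hydroxy-3,5-dimethoxyphenyl)-3,7-dioxabicyclo[3.3.0]octane | c1ccccc1COc3c(OC)cc([C@@H]4OC[C@@H]5[C@H]4CO[C@H]5c4cc(OC)c(O)c(OC)c4)cc3OC | intermediate
16 | (S)-4-benzyloxazolidin-2-one | O=C1N[C@@H](Cc2ccccc2)CO1 | starting material
17 | N-lithio (S)-4-benzyloxazolidin-2-one | [Li]N1[C@@H](Cc2ccccc2)COC1=O | intermediate
18 | (S)-4-benzyl-3-(bromoacetyl)oxazolidin-2-one | BrCC(=O)N1[C@@H](Cc2ccccc2)COC1=O | intermediate
19 | vanillin | COc1cc(C=O)ccc1O | starting material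
20 | 3-methoxy-4-(triisopropylsilyloxy)benzaldehyde | COc1cc(C=O)ccc1O[Si](C(C)C)(C(C)C)C(C)C | intermediate
21 | ring D glycolyl imide of 15 (ring D–O–CH2–CO–Xc(S), ring C O-benzyl) | c1ccccc1COc3c(OC)cc([C@@H]4OC[C@@H]5[C@H]4CO[C@H]5c4cc(OC)c(OCC(=O)N6[C@@H](Cc7ccccc7)COC6=O)c(OC)c4)cc3OC | intermediate
22 | dibutylboron Z-enolate of 21 | c1ccccc1COc3c(OC)cc([C@@H]4OC[C@@H]5[C@H]4CO[C@H]5c4cc(OC)c(O/C=C(\OB(CCCC)CCCC)N6[C@@H](Cc7ccccc7)COC6=O)c(OC)c4)cc3OC | intermediate
23 | syn-aldol imide, ring D–O–CH(CO–Xc(S))–CH(OH)–ring E(OTIPS), (2S,3R) acyl chain, ring C O-benzyl | c1ccccc1COc3c(OC)cc([C@@H]4OC[C@@H]5[C@H]4CO[C@H]5c4cc(OC)c(O[C@H](C(=O)N6[C@@H](Cc7ccccc7)COC6=O)[C@H](O)c6ccc(O[Si](C(C)C)(C(C)C)C(C)C)c(OC)c6)c(OC)c4)cc3OC | intermediate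
24 | 15 bearing on ring D–O the (1R,2R)-1,3-dihydroxy-1-[3-methoxy-4-(triisopropylsilyloxy)phenyl]propan-2-yl group (unit E threo, 7R,8R) | c1ccccc1COc3c(OC)cc([C@@H]4OC[C@@H]5[C@H]4CO[C@H]5c4cc(OC)c(O[C@H](CO)[C@H](O)c6ccc(O[Si](C(C)C)(C(C)C)C(C)C)c(OC)c6)c(OC)c4)cc3OC | intermediate
25 | C9 TBS ether of 24 | c1ccccc1COc3c(OC)cc([C@@H]4OC[C@@H]5[C@H]4CO[C@H]5c4cc(OC)c(O[C@H](CO[Si](C)(C)C(C)(C)C)[C@H](O)c6ccc(O[Si](C(C)C)(C(C)C)C(C)C)c(OC)c6)c(OC)c4)cc3OC | intermediate
26 | 25 with free ring C phenol | Oc3c(OC)cc([C@@H]4OC[C@@H]5[C@H]4CO[C@H]5c4cc(OC)c(O[C@H](CO[Si](C)(C)C(C)(C)C)[C@H](O)c6ccc(O[Si](C(C)C)(C(C)C)C(C)C)c(OC)c6)c(OC)c4)cc3OC | intermediate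
27 | ring C glycolyl imide of 26 (ring C–O–CH2–CO–Xc(S); unit E threo, C7–OH) | O=C(COc3c(OC)cc([C@@H]4OC[C@@H]5[C@H]4CO[C@H]5c4cc(OC)c(O[C@H](CO[Si](C)(C)C(C)(C)C)[C@H](O)c6ccc(O[Si](C(C)C)(C(C)C)C(C)C)c(OC)c6)c(OC)c4)cc3OC)N8[C@@H](Cc9ccccc9)COC8=O | intermediate
28 | 27 inverted and benzoylated at C7 of unit E (erythro 7S,8R) | O=C(COc3c(OC)cc([C@@H]4OC[C@@H]5[C@H]4CO[C@H]5c4cc(OC)c(O[C@H](CO[Si](C)(C)C(C)(C)C)[C@@H](OC(=O)c7ccccc7)c6ccc(O[Si](C(C)C)(C(C)C)C(C)C)c(OC)c6)c(OC)c4)cc3OC)N8[C@@H](Cc9ccccc9)COC8=O | intermediate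
29 | (R)-4-benzyloxazolidin-2-one | O=C1N[C@H](Cc2ccccc2)CO1 | starting material
30 | N-lithio (R)-4-benzyloxazolidin-2-one | [Li]N1[C@H](Cc2ccccc2)COC1=O | intermediate
31 | (R)-4-benzyl-3-(bromoacetyl)oxazolidin-2-one | BrCC(=O)N1[C@H](Cc2ccccc2)COC1=O | intermediate
32 | (E)-isoeugenol | C/C=C/c1ccc(O)c(OC)c1 | starting material
33 | (R)-4-benzyl-3-{2-[2-methoxy-4-((E)-prop-1-enyl)phenoxy]acetyl}oxazolidin-2-one | C/C=C/c1ccc(OCC(=O)N2[C@H](Cc3ccccc3)COC2=O)c(OC)c1 | intermediate
34 | dibutylboron Z-enolate of 33 | C/C=C/c1ccc(O/C=C(\OB(CCCC)CCCC)N2[C@H](Cc3ccccc3)COC2=O)c(OC)c1 | intermediate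
35 | (R)-4-benzyl-3-{(2R,3S)-3-hydroxy-3-[3-methoxy-4-(triisopropylsilyloxy)phenyl]-2-[2-methoxy-4-((E)-prop-1-enyl)phenoxy]propanoyl}oxazolidin-2-one | COc1cc([C@H](O)[C@H](C(=O)N2[C@H](Cc3ccccc3)COC2=O)Oc2ccc(/C=C/C)cc2OC)ccc1O[Si](C(C)C)(C(C)C)C(C)C | intermediate
36 | (1S,2S)-1-[3-methoxy-4-(triisopropylsilyloxy)phenyl]-2-[2-methoxy-4-((E)-prop-1-enyl)phenoxy]propane-1,3-diol | COc1cc([C@H](O)[C@H](CO)Oc2ccc(/C=C/C)cc2OC)ccc1O[Si](C(C)C)(C(C)C)C(C)C | intermediate
37 | (1S,2S)-3-(tert-butyldimethylsilyloxy)-1-[3-methoxy-4-(triisopropylsilyloxy)phenyl]-2-[2-methoxy-4-((E)-prop-1-enyl)phenoxy]propan-1-ol | COc1cc([C@H](O)[C@H](CO[Si](C)(C)C(C)(C)C)Oc2ccc(/C=C/C)cc2OC)ccc1O[Si](C(C)C)(C(C)C)C(C)C | intermediate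
38 | (1R,2S)-3-(tert-butyldimethylsilyloxy)-1-[3-methoxy-4-(triisopropylsilyloxy)phenyl]-2-[2-methoxy-4-((E)-prop-1-enyl)phenoxy]propyl benzoate | COc1cc([C@@H](OC(=O)c3ccccc3)[C@H](CO[Si](C)(C)C(C)(C)C)Oc2ccc(/C=C/C)cc2OC)ccc1O[Si](C(C)C)(C(C)C)C(C)C | intermediate
39 | (1R,2S)-3-(tert-butyldimethylsilyloxy)-2-(4-formyl-2-methoxyphenoxy)-1-[3-methoxy-4-(triisopropylsilyloxy)phenyl]propyl benzoate | COc1cc([C@@H](OC(=O)c3ccccc3)[C@H](CO[Si](C)(C)C(C)(C)C)Oc2ccc(C=O)cc2OC)ccc1O[Si](C(C)C)(C(C)C)C(C)C | intermediate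
40 | dibutylboron Z-enolate of 28 | CCCCB(CCCC)O\C(N8[C@@H](Cc9ccccc9)COC8=O)=C/Oc3c(OC)cc([C@@H]4OC[C@@H]5[C@H]4CO[C@H]5c4cc(OC)c(O[C@H](CO[Si](C)(C)C(C)(C)C)[C@@H](OC(=O)c7ccccc7)c6ccc(O[Si](C(C)C)(C(C)C)C(C)C)c(OC)c6)c(OC)c4)cc3OC | intermediate
41 | syn-aldol imide, ring C–O–CH(CO–Xc(S))–CH(OH)–ring B (2S,3R); units A and E each C7–OBz, C9–OTBS, aryl–OTIPS | COc1cc([C@@H](OC(=O)c6ccccc6)[C@H](CO[Si](C)(C)C(C)(C)C)Oc2ccc([C@@H](O)[C@@H](C(=O)N8[C@@H](Cc9ccccc9)COC8=O)Oc3c(OC)cc([C@@H]4OC[C@@H]5[C@H]4CO[C@H]5c4cc(OC)c(O[C@H](CO[Si](C)(C)C(C)(C)C)[C@@H](OC(=O)c7ccccc7)c5ccc(O[Si](C(C)C)(C(C)C)C(C)C)c(OC)c5)c(OC)c4)cc3OC)cc2OC)ccc1O[Si](C(C)C)(C(C)C)C(C)C | intermediate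
42 | tetrasilyl ether of the target (C9–OTBS on units A and E; ring A and ring E O–TIPS) | COc1cc([C@@H](O)[C@H](CO[Si](C)(C)C(C)(C)C)Oc2ccc([C@@H](O)[C@@H](CO)Oc3c(OC)cc([C@@H]4OC[C@@H]5[C@H]4CO[C@H]5c4cc(OC)c(O[C@H](CO[Si](C)(C)C(C)(C)C)[C@@H](O)c5ccc(O[Si](C(C)C)(C(C)C)C(C)C)c(OC)c5)c(OC)c4)cc3OC)cc2OC)ccc1O[Si](C(C)C)(C(C)C)C(C)C | intermediate
43 | CNP0316493.1 | COc1cc([C@@H](O)[C@H](CO)Oc2ccc([C@@H](O)[C@@H](CO)Oc3c(OC)cc([C@@H]4OC[C@@H]5[C@H]4CO[C@H]5c4cc(OC)c(O[C@H](CO)[C@@H](O)c5ccc(O)c(OC)c5)c(OC)c4)cc3OC)cc2OC)ccc1O | target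

**Totals**
Total step count: 28.
Longest linear sequence: 16 steps (1, 2, 6–9, 12–18, 26–28).

**Steps most likely to fail**

1. Step 6. Trapping of the hindered lithium enolate by the electron-rich aldehyde may be slow and reversible, so that the enolate is protonated or the aldolate reverts, leaving only the conjugate adduct. Fallback: the tandem process is split. Starting from 8 and 4, the conjugate addition is run as before and quenched with NH4Cl to isolate (4S,5S)-4-{2-[3,5-dimethoxy-4-(methoxymethoxy)phenyl]-1,3-dithian-2-yl}-5-[(1S,2R,5S)-menthyloxy]dihydrofuran-2(3H)-one F1. Its enolate is regenerated with LDA in THF at −78 °C, transmetalated with ZnCl2 and treated with 9; the zinc aldolate resists retro-aldol cleavage, and attack anti to the dithianyl group again gives 12, where the route is rejoined.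

2. Step 9. The acid strength needed to cleave the MOM ether may re-ionise the benzylic C–O bonds of the product and epimerise C2/C6, or let one benzylic cation be captured by the other benzylic hydroxyl. Fallback: phenol release is separated from ring closure by a change of the ring D protecting group.
- Starting from 7, silylation (TIPSCl, imidazole, DMF) gives 2-[3,5-dimethoxy-4-(triisopropylsilyloxy)phenyl]-1,3-dithiane F2.
- The key step with 4 and 9 gives the corresponding trans,trans dithianyl lactone F3.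
- Hg(ClO4)2/CaCO3 gives the aryl ketone F4, and LiAlH4 the tetrol F5.
- Catalytic camphorsulfonic acid in CH2Cl2 at 0 °C, with no MOM group to cleave, closes both rings to the ring D O-triisopropylsilyl ether of 15, F6.
- TBAF in THF at 0 °C then releases the phenol and returns the route at 15.

3. Step 18 (the same concern applies to step 24). The activated electron-rich benzylic oxyphosphonium may partly ionise, so inversion is incomplete, or may eliminate to the aryl enol ether. Fallback: inversion by oxidation and chelation-controlled reduction. Starting from 27, Dess–Martin periodinane buffered with NaHCO3 gives the C7 aryl ketone F7. Zn(BH4)2 in Et2O–THF at −30 °C reduces the ketone chelated to the α-aryloxy oxygen (Cram chelate model, hydride anti to the CH2OTBS group) and should leave the imide untouched at that temperature, giving the erythro (7S,8R) alcohol F8, the C7 epimer of 27. Benzoylation (BzCl, pyridine, DMAP) returns the route at 28.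

**Further compounds**
F1 | step 6 | (4S,5S)-4-{2-[3,5-dimethoxy-4-(methoxymethoxy)phenyl]-1,3-dithian-2-yl}-5-[(1S,2R,5S)-menthyloxy]dihydrofuran-2(3H)-one | O=C1C[C@H](C2(SCCCS2)c2cc(OC)c(OCOC)c(OC)c2)[C@@H](O[C@H]2C[C@@H](C)CC[C@@H]2C(C)C)O1
F2 | step 9 | 2-[3,5-dimethoxy-4-(triisopropylsilyloxy)phenyl]-1,3-dithiane | COc1cc(cc(OC)c1O[Si](C(C)C)(C(C)C)C(C)C)C1SCCCS1
F3 | step 9 | ring D O-TIPS analogue of 12 | COc1cc(cc(OC)c1OCc1ccccc1)[C@H](O)[C@@H]1C(=O)O[C@H](O[C@H]2C[C@@H](C)CC[C@@H]2C(C)C)[C@H]1C1(SCCCS1)c1cc(OC)c(O[Si](C(C)C)(C(C)C)C(C)C)c(OC)c1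
F4 | step 9 | ring D O-TIPS analogue of 13 | COc1cc(cc(OC)c1OCc1ccccc1)[C@H](O)[C@@H]1C(=O)O[C@H](O[C@H]2C[C@@H](C)CC[C@@H]2C(C)C)[C@H]1C(=O)c1cc(OC)c(O[Si](C(C)C)(C(C)C)C(C)C)c(OC)c1
F5 | step 9 | ring D O-TIPS analogue of 14 | COc1cc(cc(OC)c1OCc1ccccc1)[C@H](O)[C@H](CO)[C@@H](CO)C(O)c1cc(OC)c(O[Si](C(C)C)(C(C)C)C(C)C)c(OC)c1
F6 | step 9 | ring D O-triisopropylsilyl ether of 15 | c1ccccc1COc3c(OC)cc([C@@H]4OC[C@@H]5[C@H]4CO[C@H]5c4cc(OC)c(O[Si](C(C)C)(C(C)C)C(C)C)c(OC)c4)cc3OC
F7 | step 18 | C7 ketone of 27 (unit E aryl ketone, 8R) | O=C(COc3c(OC)cc([C@@H]4OC[C@@H]5[C@H]4CO[C@H]5c4cc(OC)c(O[C@H](CO[Si](C)(C)C(C)(C)C)C(=O)c6ccc(O[Si](C(C)C)(C(C)C)C(C)C)c(OC)c6)c(OC)c4)cc3OC)N8[C@@H](Cc9ccccc9)COC8=O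
F8 | step 18 | C7 epimer of 27 (unit E erythro 7S,8R, C7–OH) | O=C(COc3c(OC)cc([C@@H]4OC[C@@H]5[C@H]4CO[C@H]5c4cc(OC)c(O[C@H](CO[Si](C)(C)C(C)(C)C)[C@@H](O)c6ccc(O[Si](C(C)C)(C(C)C)C(C)C)c(OC)c6)c(OC)c4)cc3OC)N8[C@@H](Cc9ccccc9)COC8=O
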